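**Plan**
1. Numbering (ent-kaurane): lactone C19(=O)–O–C6, ring A C1–C5/C10, C7 methylene, bicyclo[3.2.1]octenone C8, C9(=O), C11=C12, C13, C14 (bridge CH2), C15 (OAc), C16=C17.
2. Enabling feature: the C15 oxygen sits endo, 1,4 to the enone β-carbon C12 (through C16 and C13), so the bicyclo[3.2.1]octenone is the ring-opened (retro-oxa-Michael) form of a cage in which that oxygen bridges C15 and C12; reclosing it makes O, C15, C8, C9(=O), C11, C12 a tetrahydropyran-4-one ring.
3. Retrosynthesis: acetate and C11=C12 from the cage ether; then C8–C14 and C15–C16 are cut together to a 2,3-dihydro-4H-pyran-4-one (vinylogous ester O–C15=C8–C9=O) whose C12 substituent is C13 bearing a 1-iodovinyl group (C16=C17) and CH2OTs (C14); the pyranone from a hetero-Diels–Alder of an aminosiloxy diene (C15, C8, C9, C11) with aldehyde C12; C6–C7 by radical addition to acrolein; ring A by metathesis on a butenolide-derived lactone.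
4. Forward: lactone ring (given), C5 and C4 substituents, ring A (C1=C10), C10 carbinol, chain C7–C8–C15, diene, pyranone ring, then in one flask the tetrahydrofuran bridge with ring D and ring C, bridge opening with acetylation, desilylation.
5. Stereochemistry: C6 of commercial butenolide 1 controls C5, then C4 and C10, and is re-set by convex-face radical addition; C13 from organocatalytic α-hydroxymethylation; the temporary C12 centre from Felkin–Anh addition; C8 and C15 from the tethers of the key step.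

Key step: step 21

Remark: Lac-OH = (1R,3aR,7R,7aS)-7-hydroxy-3a,7-dimethyl-3-oxooctahydroisobenzofuran-1-yl; Lac-OTBS = its 7-O-tert-butyldimethylsilyl ether; atom numbers in the Why lines are those of plan line 1.

**Route**

Step 1
Reactants: 1 (S)-5-(hydroxymethyl)furan-2(5H)-one
Product: 2 (S)-5-{[(tert-butyldiphenylsilyl)oxy]methyl}furan-2(5H)-one
Conditions: TBDPSCl, imidazole, CH2Cl2, 0 °C to rt
Reagents that add atoms: tert-butyl(chloro)diphenylsilane, CC(C)(C)[Si](Cl)(c1ccccc1)c1ccccc1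
Why: Silylation of the primary alcohol should give a bulky ether that shields one face of the butenolide for step 2; no new stereocentre.

Step 2
Reactants: 2 (S)-5-{[(tert-butyldiphenylsilyl)oxy]methyl}furan-2(5H)-one
Product: 3 (4R,5S)-5-{[(tert-butyldiphenylsilyl)oxy]methyl}-4-(prop-1-en-2-yl)dihydrofuran-2(3H)-one
Conditions: CH2=C(CH3)MgBr (2.4 equiv), CuI (1.2 equiv), THF, −78 to −30 °C; aq. NH4Cl
Reagents that add atoms: isopropenylmagnesium bromide, C=C(C)[Mg]Br
Why: Cuprate conjugate addition to the butenolide should occur anti to the C6 silyloxymethyl group and so set C5 (trans).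

Step 3
Reactants: 3 (4R,5S)-5-{[(tert-butyldiphenylsilyl)oxy]methyl}-4-(prop-1-en-2-yl)dihydrofuran-2(3H)-one
Product: 4 (3S,4R,5S)-3-(but-3-en-1-yl)-5-{[(tert-butyldiphenylsilyl)oxy]methyl}-4-(prop-1-en-2-yl)dihydrofuran-2(3H)-one
Conditions: LDA, THF, −78 °C; 4-iodobut-1-ene, HMPA, −78 to −20 °C
Reagents that add atoms: 4-iodobut-1-ene, C=CCCI
Why: Lactone enolate alkylation should place the butenyl group trans to the C5 isopropenyl group; this centre is re-formed in step 4, so its configuration is not critical.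

Step 4
Reactants: 4 (3S,4R,5S)-3-(but-3-en-1-yl)-5-{[(tert-butyldiphenylsilyl)oxy]methyl}-4-(prop-1-en-2-yl)dihydrofuran-2(3H)-one
Product: 5 (3R,4S,5S)-3-(but-3-en-1-yl)-5-{[(tert-butyldiphenylsilyl)oxy]methyl}-3-methyl-4-(prop-1-en-2-yl)dihydrofuran-2(3H)-one
Conditions: LDA, THF, −78 °C; MeI, −78 to 0 °C
Reagents that add atoms: iodomethane, CI
Why: The second enolate alkylation should create quaternary C4 with the methyl group entering anti to the isopropenyl group, which leaves butenyl and isopropenyl cis as the metathesis needs.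

Step 5
Reactants: 5 (3R,4S,5S)-3-(but-3-en-1-yl)-5-{[(tert-butyldiphenylsilyl)oxy]methyl}-3-methyl-4-(prop-1-en-2-yl)dihydrofuran-2(3H)-one
Product: 6 (3S,3aS,7aR)-3-{[(tert-butyldiphenylsilyl)oxy]methyl}-4,7a-dimethyl-3a,6,7,7a-tetrahydroisobenzofuran-1(3H)-one
Conditions: second-generation Grubbs catalyst RuCl2(=CHPh)(H2IMes)(PCy3) (5 mol%), CH2Cl2, 40 °C
Reagents that add atoms: none
Why: Ring-closing metathesis of the terminal alkene with the isopropenyl group should close ring A as a cis-fused cyclohexene with the C1=C10 trisubstituted double bond; no new stereocentre.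

Step 6
Reactants: 6 (3S,3aS,7aR)-3-{[(tert-butyldiphenylsilyl)oxy]methyl}-4,7a-dimethyl-3a,6,7,7a-tetrahydroisobenzofuran-1(3H)-one
Product: 7 (3S,3aS,4R,7aR)-3-{[(tert-butyldiphenylsilyl)oxy]methyl}-4-hydroxy-4,7a-dimethylhexahydroisobenzofuran-1(3H)-one
Conditions: Co(acac)2 (20 mol%), PhSiH3, O2 (1 atm), THF, rt
Reagents that add atoms: dioxygen, O=O
Why: Mukaiyama hydration (hydrogen-atom transfer, Markovnikov) should give the tertiary C10 alcohol, with oxygen captured on the face away from the lactone ring because the axial approach is blocked by the axial lactone carbonyl carbon on C4.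

Step 7
Reactants: 7 (3S,3aS,4R,7aR)-3-{[(tert-butyldiphenylsilyl)oxy]methyl}-4-hydroxy-4,7a-dimethylhexahydroisobenzofuran-1(3H)-one
Product: 8 (3S,3aS,4R,7aR)-4-hydroxy-3-(hydroxymethyl)-4,7a-dimethylhexahydroisobenzofuran-1(3H)-one
Conditions: n-Bu4NF, AcOH, THF, 0 °C to rt
Reagents that add atoms: none
Why: Buffered fluoride desilylation should free the primary alcohol without opening the lactone.

Step 8
Reactants: 8 (3S,3aS,4R,7aR)-4-hydroxy-3-(hydroxymethyl)-4,7a-dimethylhexahydroisobenzofuran-1(3H)-one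
Product: 9 (1S,3aR,7R,7aS)-7-hydroxy-3a,7-dimethyl-3-oxooctahydroisobenzofuran-1-carboxylic acid
Conditions: TEMPO (20 mol%), PhI(OAc)2 (2.2 equiv), MeCN/H2O 1:1, rt
Reagents that add atoms: water, O
Why: TEMPO/PhI(OAc)2 oxidation should take the primary alcohol to the carboxylic acid while the tertiary alcohol is inert.

Step 9
Reactants: 9 (1S,3aR,7R,7aS)-7-hydroxy-3a,7-dimethyl-3-oxooctahydroisobenzofuran-1-carboxylic acid
Product: 10 3-(Lac-OH)propanal
Conditions: Ir[dF(CF3)ppy]2(dtbbpy)PF6 (1 mol%), K2HPO4, acrolein (3 equiv), DMF, blue LEDs, rt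
Reagents that add atoms: acrolein, C=CC=O
Why: Photoredox decarboxylative Giese addition should add the α-acyloxy C6 radical to acrolein from the convex face (anti to ring A), which re-sets C6 with C7 exo and installs C7, C8 and C15.

Step 10
Reactants: 10 3-(Lac-OH)propanal
Product: 12 (E)-3-[(Lac-OH)methyl]-4-(pyrrolidin-1-yl)but-3-en-2-one, via enamine 11 (not isolated)
Conditions: pyrrolidine, K2CO3, CH2Cl2, 0 °C; then Et3N, AcCl, −20 °C to rt
Reagents that add atoms: pyrrolidine, C1CCNC1; acetyl chloride, CC(=O)Cl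
Why: Stork enamine C-acylation should place the acetyl group (C9, C11) on C8 and give the vinylogous amide; no stereocentre is formed.

Step 11
Reactants: 12 (E)-3-[(Lac-OH)methyl]-4-(pyrrolidin-1-yl)but-3-en-2-one
Product: 13 1-{(1E)-3-[(tert-butyldimethylsilyl)oxy]-2-[(Lac-OTBS)methyl]buta-1,3-dien-1-yl}pyrrolidine
Conditions: TBSOTf (2.5 equiv), Et3N, Et2O, −78 to 0 °C; used crude
Reagents that add atoms: tert-butyldimethylsilyl trifluoromethanesulfonate, CC(C)(C)[Si](C)(C)OS(=O)(=O)C(F)(F)F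
Why: Soft enolisation with O-silylation of the vinylogous amide should give the 1-amino-3-siloxy diene and at the same time protect the tertiary alcohol as its silyl ether.

Step 12
Reactants: 14 3-[(tert-butyldimethylsilyl)oxy]propanal
Product: 15 (S)-3-[(tert-butyldimethylsilyl)oxy]-2-(hydroxymethyl)propanal
Conditions: aq. CH2O (37%), (S)-α,α-diphenylprolinol trimethylsilyl ether (10 mol%), pH 7 phosphate buffer, toluene, rt
Reagents that add atoms: formaldehyde, C=O
Why: Enamine-catalysed α-hydroxymethylation (cross-aldol with formaldehyde) should set C13, the diarylprolinol silyl ether shielding one face of the enamine.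

Step 13
Reactants: 15 (S)-3-[(tert-butyldimethylsilyl)oxy]-2-(hydroxymethyl)propanal
Product: 16 (R)-3-[(tert-butyldimethylsilyl)oxy]-2-{[(tert-butyldiphenylsilyl)oxy]methyl}propanal
Conditions: TBDPSCl, imidazole, CH2Cl2, −20 to 0 °C
Reagents that add atoms: tert-butyl(chloro)diphenylsilane, CC(C)(C)[Si](Cl)(c1ccccc1)c1ccccc1
Why: Silylation of the new hydroxyl should block retro-aldol and differentiate the two oxymethyl arms (TBS arm becomes C12, TBDPS arm C14).

Step 14
Reactants: 16 (R)-3-[(tert-butyldimethylsilyl)oxy]-2-{[(tert-butyldiphenylsilyl)oxy]methyl}propanal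
Product: 17 (R)-tert-butyl[(2-{[(tert-butyldimethylsilyl)oxy]methyl}but-3-yn-1-yl)oxy]diphenylsilane
Conditions: dimethyl (1-diazo-2-oxopropyl)phosphonate, K2CO3, MeOH, 0 °C to rt
Reagents that add atoms: dimethyl (1-diazo-2-oxopropyl)phosphonate, CC(=O)C(=[N+]=[N-])P(=O)(OC)OC
Why: Ohira–Bestmann homologation should convert the aldehyde into the terminal alkyne (C16≡C17) quickly enough to keep the C13 configuration.

Step 15
Reactants: 17 (R)-tert-butyl[(2-{[(tert-butyldimethylsilyl)oxy]methyl}but-3-yn-1-yl)oxy]diphenylsilane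
Product: 19 (R)-tert-butyl[(2-{[(tert-butyldimethylsilyl)oxy]methyl}-3-iodobut-3-en-1-yl)oxy]diphenylsilane, via alkenylalane 18 (not isolated)
Conditions: Ni(dppp)Cl2 (3 mol%), i-Bu2AlH, THF, 0 °C to rt; then N-iodosuccinimide, −78 to 0 °C
Reagents that add atoms: N-iodosuccinimide, O=C1CCC(=O)N1I
Why: Nickel-catalysed α-selective hydroalumination of the terminal alkyne followed by iodinolysis should give the 2-iodoalkene (iodine on C16).

Step 16
Reactants: 19 (R)-tert-butyl[(2-{[(tert-butyldimethylsilyl)oxy]methyl}-3-iodobut-3-en-1-yl)oxy]diphenylsilane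
Product: 20 (R)-2-{[(tert-butyldiphenylsilyl)oxy]methyl}-3-iodobut-3-en-1-ol
Conditions: camphorsulfonic acid (10 mol%), MeOH/CH2Cl2, 0 °C
Reagents that add atoms: none
Why: Acid-catalysed methanolysis should remove the primary TBS ether selectively in the presence of the more robust primary TBDPS ether.

Step 17
Reactants: 20 (R)-2-{[(tert-butyldiphenylsilyl)oxy]methyl}-3-iodobut-3-en-1-ol
Product: 21 (S)-2-{[(tert-butyldiphenylsilyl)oxy]methyl}-3-iodobut-3-enal
Conditions: Dess–Martin periodinane, NaHCO3, CH2Cl2, 0 °C; used at once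
Reagents that add atoms: none
Why: Buffered Dess–Martin oxidation should give the β,γ-unsaturated aldehyde (C12) without epimerising C13 or moving the double bond.

Step 18
Reactants: 13 1-{(1E)-3-[(tert-butyldimethylsilyl)oxy]-2-[(Lac-OTBS)methyl]buta-1,3-dien-1-yl}pyrrolidine, 21 (S)-2-{[(tert-butyldiphenylsilyl)oxy]methyl}-3-iodobut-3-enal
Product: 23 (R)-2-[(S)-1-{[tert-butyldiphenylsilyl]oxy}-3-iodobut-3-en-2-yl]-5-[(Lac-OTBS)methyl]-2,3-dihydro-4H-pyran-4-one, via cycloadduct 22 (not isolated)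
Conditions: CHCl3, rt; then AcCl, CH2Cl2, −78 °C
Reagents that add atoms: none
Why: Hetero-Diels–Alder reaction of the 1-amino-3-siloxy diene with the aldehyde, then acyl-chloride-induced loss of the amine and silyl group, should give the dihydropyranone and join the two halves; C12 should be set (R) by Felkin–Anh addition with the 1-iodovinyl group as the large substituent.

Step 19
Reactants: 23 (R)-2-[(S)-1-{[tert-butyldiphenylsilyl]oxy}-3-iodobut-3-en-2-yl]-5-[(Lac-OTBS)methyl]-2,3-dihydro-4H-pyran-4-one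
Product: 24 (R)-2-[(S)-1-hydroxy-3-iodobut-3-en-2-yl]-5-[(Lac-OTBS)methyl]-2,3-dihydro-4H-pyran-4-one
Conditions: n-Bu4NF, AcOH, THF, 0 °C to rt
Reagents that add atoms: none
Why: Buffered fluoride should cleave the primary TBDPS ether while the hindered tertiary TBS ether and the base-sensitive pyranone survive.

Step 20
Reactants: 24 (R)-2-[(S)-1-hydroxy-3-iodobut-3-en-2-yl]-5-[(Lac-OTBS)methyl]-2,3-dihydro-4H-pyran-4-one
Product: 25 (S)-2-{(R)-5-[(Lac-OTBS)methyl]-4-oxo-3,4-dihydro-2H-pyran-2-yl}-3-iodobut-3-en-1-yl 4-methylbenzenesulfonate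
Conditions: TsCl, pyridine, DMAP (cat.), CH2Cl2, 0 °C
Reagents that add atoms: 4-methylbenzenesulfonyl chloride, Cc1ccc(cc1)S(=O)(=O)Cl
Why: Sulfonylation of the primary alcohol should turn C14 into the electrophile for the key step, a change that is only possible now because C12 is no longer a carbonyl.

Step 21
Reactants: 25 (S)-2-{(R)-5-[(Lac-OTBS)methyl]-4-oxo-3,4-dihydro-2H-pyran-2-yl}-3-iodobut-3-en-1-yl 4-methylbenzenesulfonate
Product: 28 caged ether ketone (target skeleton with C11–C12 saturated, an ether oxygen bridging C15 and C12 on the endo face, O-TBS on C10), via alkenylcuprate 26 (not isolated), via lithium enolate 27 (not isolated)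
Conditions: (PhCMe2CH2)2CuLi (1.2 equiv, from PhCMe2CH2Li and CuI), THF/Et2O, −78 to 0 °C; then HMPA, 0 °C to rt
Reagents that add atoms: none
Why: Proposed new method: iodine–copper exchange with the non-transferable neophyl cuprate should turn the 2-iodoalkene into alkenylcuprate 26 in the presence of the ketone; its C16 then adds 1,4 to the vinylogous ester at C15 (5-exo-trig, closing the tetrahydrofuran ring O–C15–C16–C13–C12) to give the regiodefined enolate 27, whose C8 displaces the primary tosylate on C14 (5-exo-tet for the five-membered ring C8–C14–C13–C16–C15, which also completes the six-membered ring C8–C9–C11–C12–C13–C14). The closest known reaction type is the methylenecyclopentane annulation of enones with 4-halobut-1-en-2-yl cuprates (conjugate addition, then intramolecular enolate alkylation), combined here with halogen–copper exchange so that the whole three-carbon unit is tethered and both bonds form in one flask. C15 is set by the tether, because the alkenyl group can only reach the pyranone face that carries the C12 substituent (2,6-cis), which leaves the ring oxygen endo on C15; C8 is set because C14 is held on that same face of the enolate, forcing C7 to the other; C13 comes from 21 unchanged. The step needs 1,4- and not 1,2-addition (secured by copper and by the weakly electrophilic vinylogous ester carbonyl), the (12R,13S) relationship that points C14 at C8 (secured in step 18), and C-alkylation ahead of β-elimination of the bridging oxygen (favoured by the good leaving group, HMPA and low temperature; O-alkylation would need a bridged seven-membered ring).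

Step 22
Reactants: 28 caged ether ketone
Product: 30 target skeleton carrying C15-OAc, the C11=C12 enone and O-TBS on C10, via hydroxy enone 29 (not isolated)
Conditions: DBU, Ac2O, DMAP (cat.), CH2Cl2, 0 °C to rt
Reagents that add atoms: acetic anhydride, CC(=O)OC(C)=O
Why: Base-induced retro-oxa-Michael (E1cB) elimination can only start from C11 because C8 is quaternary, so it should release cage strain, form the C11=C12 enone and free the C15 oxygen, which is acetylated at once with its endo configuration retained.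

Step 23
Reactants: 30 target skeleton carrying C15-OAc, the C11=C12 enone and O-TBS on C10
Product: 31 CNP0172716.1, (4R,5S,6R,8R,10R,13S,15R)-15-acetoxy-10-hydroxy-9-oxo-9,10-seco-ent-kaura-11,16-dien-19,6-olide
Conditions: HF·pyridine, THF, 0 to 40 °C
Reagents that add atoms: none
Why: Fluoride-mediated cleavage of the tertiary silyl ether should free the C10 alcohol without touching the allylic acetate, enone or lactone.

**Compound list**
1 | (S)-5-(hydroxymethyl)furan-2(5H)-one | OC[C@H]1OC(=O)C=C1 | starting material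
2 | (S)-5-{[(tert-butyldiphenylsilyl)oxy]methyl}furan-2(5H)-one | CC(C)(C)[Si](c1ccccc1)(c1ccccc1)OC[C@H]1OC(=O)C=C1 | intermediate
3 | (4R,5S)-5-{[(tert-butyldiphenylsilyl)oxy]methyl}-4-(prop-1-en-2-yl)dihydrofuran-2(3H)-one | CC(C)(C)[Si](c1ccccc1)(c1ccccc1)OC[C@H]1OC(=O)C[C@@H]1C(C)=C | intermediate
4 | (3S,4R,5S)-3-(but-3-en-1-yl)-5-{[(tert-butyldiphenylsilyl)oxy]methyl}-4-(prop-1-en-2-yl)dihydrofuran-2(3H)-one | CC(C)(C)[Si](c1ccccc1)(c1ccccc1)OC[C@H]1OC(=O)[C@@H](CCC=C)[C@@H]1C(C)=C | intermediate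
5 | (3R,4S,5S)-3-(but-3-en-1-yl)-5-{[(tert-butyldiphenylsilyl)oxy]methyl}-3-methyl-4-(prop-1-en-2-yl)dihydrofuran-2(3H)-one | CC(C)(C)[Si](c1ccccc1)(c1ccccc1)OC[C@H]1OC(=O)[C@](C)(CCC=C)[C@@H]1C(C)=C | intermediate
6 | (3S,3aS,7aR)-3-{[(tert-butyldiphenylsilyl)oxy]methyl}-4,7a-dimethyl-3a,6,7,7a-tetrahydroisobenzofuran-1(3H)-one | CC(C)(C)[Si](c1ccccc1)(c1ccccc1)OC[C@H]1OC(=O)[C@]2(C)CCC=C(C)[C@H]12 | intermediate
7 | (3S,3aS,4R,7aR)-3-{[(tert-butyldiphenylsilyl)oxy]methyl}-4-hydroxy-4,7a-dimethylhexahydroisobenzofuran-1(3H)-one | CC(C)(C)[Si](c1ccccc1)(c1ccccc1)OC[C@H]1OC(=O)[C@]2(C)CCC[C@@](C)(O)[C@H]12 | intermediate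
8 | (3S,3aS,4R,7aR)-4-hydroxy-3-(hydroxymethyl)-4,7a-dimethylhexahydroisobenzofuran-1(3H)-one | OC[C@H]1OC(=O)[C@]2(C)CCC[C@@](C)(O)[C@H]12 | intermediate
9 | (1S,3aR,7R,7aS)-7-hydroxy-3a,7-dimethyl-3-oxooctahydroisobenzofuran-1-carboxylic acid | OC(=O)[C@H]1OC(=O)[C@]2(C)CCC[C@@](C)(O)[C@H]12 | intermediate
10 | 3-(Lac-OH)propanal | O=CCC[C@H]1OC(=O)[C@]2(C)CCC[C@@](C)(O)[C@H]12 | intermediate
11 | (E)-1-[3-(Lac-OH)prop-1-en-1-yl]pyrrolidine (enamine, not isolated) | C1CCN(C1)/C=C/C[C@H]2OC(=O)[C@]3(C)CCC[C@@](C)(O)[C@H]23 | intermediate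
12 | (E)-3-[(Lac-OH)methyl]-4-(pyrrolidin-1-yl)but-3-en-2-one | CC(=O)/C(C[C@H]1OC(=O)[C@]2(C)CCC[C@@](C)(O)[C@H]12)=C/N3CCCC3 | intermediate
13 | 1-{(1E)-3-[(tert-butyldimethylsilyl)oxy]-2-[(Lac-OTBS)methyl]buta-1,3-dien-1-yl}pyrrolidine | C=C(O[Si](C)(C)C(C)(C)C)/C(C[C@H]1OC(=O)[C@]2(C)CCC[C@@](C)(O[Si](C)(C)C(C)(C)C)[C@H]12)=C/N3CCCC3 | intermediate
14 | 3-[(tert-butyldimethylsilyl)oxy]propanal | CC(C)(C)[Si](C)(C)OCCC=O | starting material
15 | (S)-3-[(tert-butyldimethylsilyl)oxy]-2-(hydroxymethyl)propanal | O=C[C@@H](CO)CO[Si](C)(C)C(C)(C)C | intermediate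
16 | (R)-3-[(tert-butyldimethylsilyl)oxy]-2-{[(tert-butyldiphenylsilyl)oxy]methyl}propanal | O=C[C@@H](CO[Si](c1ccccc1)(c1ccccc1)C(C)(C)C)CO[Si](C)(C)C(C)(C)C | intermediate
17 | (R)-tert-butyl[(2-{[(tert-butyldimethylsilyl)oxy]methyl}but-3-yn-1-yl)oxy]diphenylsilane | C#C[C@@H](CO[Si](c1ccccc1)(c1ccccc1)C(C)(C)C)CO[Si](C)(C)C(C)(C)C | intermediate
18 | diisobutyl(alken-2-yl)alane from 17 (aluminium on C16, not isolated) | C=C([Al](CC(C)C)CC(C)C)[C@@H](CO[Si](c1ccccc1)(c1ccccc1)C(C)(C)C)CO[Si](C)(C)C(C)(C)C | intermediate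
19 | (R)-tert-butyl[(2-{[(tert-butyldimethylsilyl)oxy]methyl}-3-iodobut-3-en-1-yl)oxy]diphenylsilane | C=C(I)[C@@H](CO[Si](c1ccccc1)(c1ccccc1)C(C)(C)C)CO[Si](C)(C)C(C)(C)C | intermediate
20 | (R)-2-{[(tert-butyldiphenylsilyl)oxy]methyl}-3-iodobut-3-en-1-ol | C=C(I)[C@@H](CO[Si](c1ccccc1)(c1ccccc1)C(C)(C)C)CO | intermediate
21 | (S)-2-{[(tert-butyldiphenylsilyl)oxy]methyl}-3-iodobut-3-enal | C=C(I)[C@@H](CO[Si](c1ccccc1)(c1ccccc1)C(C)(C)C)C=O | intermediate
22 | 2,6-cis cycloadduct: 2-(pyrrolidin-1-yl)-4-silyloxy-3,6-dihydro-2H-pyran bearing the C13 side chain on C6 and CH2-Lac-OTBS on C3 (not isolated) | CC(C)(C)[Si](C)(C)OC1=C(C[C@H]2OC(=O)[C@]3(C)CCC[C@@](C)(O[Si](C)(C)C(C)(C)C)[C@H]23)[C@@H](N4CCCC4)O[C@@H]([C@H](CO[Si](c5ccccc5)(c5ccccc5)C(C)(C)C)C(I)=C)C1 | intermediate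
23 | (R)-2-[(S)-1-{[tert-butyldiphenylsilyl]oxy}-3-iodobut-3-en-2-yl]-5-[(Lac-OTBS)methyl]-2,3-dihydro-4H-pyran-4-one | C=C(I)[C@@H](CO[Si](c1ccccc1)(c1ccccc1)C(C)(C)C)[C@H]1CC(=O)C(C[C@H]2OC(=O)[C@]3(C)CCC[C@@](C)(O[Si](C)(C)C(C)(C)C)[C@H]23)=CO1 | intermediate
24 | (R)-2-[(S)-1-hydroxy-3-iodobut-3-en-2-yl]-5-[(Lac-OTBS)methyl]-2,3-dihydro-4H-pyran-4-one | C=C(I)[C@@H](CO)[C@H]1CC(=O)C(C[C@H]2OC(=O)[C@]3(C)CCC[C@@](C)(O[Si](C)(C)C(C)(C)C)[C@H]23)=CO1 | intermediate
25 | (S)-2-{(R)-5-[(Lac-OTBS)methyl]-4-oxo-3,4-dihydro-2H-pyran-2-yl}-3-iodobut-3-en-1-yl 4-methylbenzenesulfonate | C=C(I)[C@@H](COS(=O)(=O)c1ccc(C)cc1)[C@H]1CC(=O)C(C[C@H]2OC(=O)[C@]3(C)CCC[C@@](C)(O[Si](C)(C)C(C)(C)C)[C@H]23)=CO1 | intermediate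
26 | lithium alkenyl(neophyl)cuprate from 25 (copper on C16, not isolated) | [Li+].C=C([Cu-]CC(C)(C)c1ccccc1)[C@@H](COS(=O)(=O)c1ccc(C)cc1)[C@H]1CC(=O)C(C[C@H]2OC(=O)[C@]3(C)CCC[C@@](C)(O[Si](C)(C)C(C)(C)C)[C@H]23)=CO1 | intermediate
27 | lithium enolate (C8=C9–OLi) of the 8-oxabicyclo[3.2.1]octanone formed by C16–C15 closure, tosylate intact (not isolated) | C=C1[C@@H](COS(=O)(=O)c2ccc(C)cc2)[C@H]3CC(O[Li])=C(C[C@H]4OC(=O)[C@]5(C)CCC[C@@](C)(O[Si](C)(C)C(C)(C)C)[C@H]45)[C@@H]1O3 | intermediate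
28 | caged ether ketone: target skeleton with C11–C12 saturated, ether oxygen bridging C15 and C12 (endo), O-TBS on C10 | C=C1[C@@H]2[C@H]3CC(=O)[C@@](C[C@H]4OC(=O)[C@]5(C)CCC[C@@](C)(O[Si](C)(C)C(C)(C)C)[C@H]45)(C2)[C@@H]1O3 | intermediate
29 | hydroxy enone: 15-hydroxy analogue of 30 (not isolated) | C=C1[C@@H]2C=CC(=O)[C@@](C[C@H]3OC(=O)[C@]4(C)CCC[C@@](C)(O[Si](C)(C)C(C)(C)C)[C@H]34)(C2)[C@@H]1O | intermediate
30 | 10-O-tert-butyldimethylsilyl ether of the target | C=C1[C@@H]2C=CC(=O)[C@@](C[C@H]3OC(=O)[C@]4(C)CCC[C@@](C)(O[Si](C)(C)C(C)(C)C)[C@H]34)(C2)[C@@H]1OC(C)=O | intermediate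
31 | CNP0172716.1, (4R,5S,6R,8R,10R,13S,15R)-15-acetoxy-10-hydroxy-9-oxo-9,10-seco-ent-kaura-11,16-dien-19,6-olide | C=C1[C@@H]2C=CC(=O)[C@@](C[C@H]3OC(=O)[C@]4(C)CCC[C@@](C)(O)[C@H]34)(C2)[C@@H]1OC(C)=O | target

**Step count and risks**
Total steps: 23. Longest linear sequence: 17 (steps 1–11 and 18–23); the aldehyde branch is steps 12–17.

Most likely to fail:

1. Step 21 (proposed new method). The iodine–copper exchange on the unactivated 2-iodoalkene may be slow. The in-flask alkylation may also lose to β-elimination of the bridging oxygen from the enolate, or to proton quench, so that the sequence stops after the first ring closure. Fallback with known reactions, from 25: nickel-catalysed reductive conjugate addition of the alkenyl iodide to the enone with chlorotriethylsilane (NiCl2(dme), neocuproine, Mn powder, Et3SiCl, DMF) should give the isolable, regiodefined triethylsilyl enol ether F1. Anhydrous benzyltrimethylammonium fluoride (THF, molecular sieves) should then release the ammonium enolate and close the C8–C14 bond by intramolecular C-alkylation, returning to the route at 28.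

2. Step 18. Facial selectivity at C12 may be insufficient, and the basic amino diene may epimerise C13 or move the double bond of the β,γ-unsaturated aldehyde during a slow cycloaddition. Fallback, from 12 and 21: diisopinocampheylboron chloride (the enantiomer matched to the Felkin–Anh sense, 2.2 equiv) and Et3N should form the boron enolate of the methyl ketone at −78 °C. Aldol addition to 21 at −78 °C, through a closed transition state with no free amine, should give the β-hydroxy vinylogous amide F2. Trifluoroacetic acid should close the ring by O-addition and loss of pyrrolidine to the dihydropyranone with a free tertiary alcohol F3, and TBSOTf/2,6-lutidine returns to the route at 23.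

3. Step 6. Oxygen capture by the planar C10 radical may show poor facial selectivity (capture syn to the lactone gives the C10 epimer), and the radical may be reduced instead. Fallback, from 6: OsO4 (cat.)/N-methylmorpholine N-oxide dihydroxylation from the face opposite the lactone should give the cis-diol F4. Selective thionocarbonate formation at the secondary hydroxyl (PhOC(S)Cl, pyridine, DMAP) should give the O-phenyl thionocarbonate F5, and Barton–McCombie deoxygenation (Bu3SnH, AIBN, toluene, 80 °C) returns to the route at 7.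

Further compounds
F1 | step 21 | triethylsilyl enol ether (C8=C9–OSiEt3) of the 8-oxabicyclo[3.2.1]octanone formed by C16–C15 closure, tosylate intact | C=C1[C@@H](COS(=O)(=O)c2ccc(C)cc2)[C@H]3CC(O[Si](CC)(CC)CC)=C(C[C@H]4OC(=O)[C@]5(C)CCC[C@@](C)(O[Si](C)(C)C(C)(C)C)[C@H]45)[C@@H]1O3
F2 | step 18 | (E)-aldol adduct: (12R,13S)-β-hydroxy ketone of 12 with 21 | C=C(I)[C@@H](CO[Si](c1ccccc1)(c1ccccc1)C(C)(C)C)[C@H](O)CC(=O)/C(C[C@H]2OC(=O)[C@]3(C)CCC[C@@](C)(O)[C@H]23)=C/N4CCCC4
F3 | step 18 | (R)-2-[(S)-1-{[tert-butyldiphenylsilyl]oxy}-3-iodobut-3-en-2-yl]-5-[(Lac-OH)methyl]-2,3-dihydro-4H-pyran-4-one | C=C(I)[C@@H](CO[Si](c1ccccc1)(c1ccccc1)C(C)(C)C)[C@H]1CC(=O)C(C[C@H]2OC(=O)[C@]3(C)CCC[C@@](C)(O)[C@H]23)=CO1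
F4 | step 6 | cis-4,5-diol of 6 (both hydroxyls on the face opposite the lactone) | CC(C)(C)[Si](c1ccccc1)(c1ccccc1)OC[C@H]1OC(=O)[C@]2(C)CC[C@@H](O)[C@@](C)(O)[C@H]12
F5 | step 6 | O-phenyl thionocarbonate of F4 at the secondary hydroxyl | CC(C)(C)[Si](c1ccccc1)(c1ccccc1)OC[C@H]1OC(=O)[C@]2(C)CC[C@@H](OC(=S)Oc3ccccc3)[C@@](C)(O)[C@H]12
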